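**Plan** (drimane numbering)
1. Retrosynthesis: cut the C11–O aryl ether (isofraxidin) and the C3–O acyl bond (isovalerate). Mask the C6 ketone as its 5,7-dien-6-yl methyl ether. Then cut C5–C10 and C8–C9 together and restore a CO2 bridge between C5 and C8.
2. Enabling feature: in ring B the run C5–C6(=O)–C7=C8(CH3) has the substitution pattern of C3–C4(OMe)–C5–C6(CH3) of 4-methoxy-6-methyl-2-pyrone. The other two ring atoms, tertiary C9 and methyl-bearing quaternary C10, are neighbours, like the two carbons of a trisubstituted alkene. C1 to C4 of ring A then serve as the tether.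
3. Forward: the chain grows from pyrone C3, with C4–C5 made by a Claisen shift, C2–C3 by Grignard addition, C9–C11 by carbonylation and C10–CH3 by carbocupration. Rings A and B close in one thermal operation, the coumarin and the ester arm follow, and the enone is unmasked last.
4. Stereochemistry: a CBS reduction sets C3 (S, 3β), and this centre steers the face of the cycloaddition (C10). The Z-alkene fixes C9 against C10. C3 is then inverted by oxidation and LiBH(s-Bu)3 reduction, and C5 arises by protonation to the trans ring fusion in the last step.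

Key step: step 11

Remark: drimane numbers are also used for the open-chain precursors, and β is the face of the C10 methyl. The bridged lactone of the key step is drawn as its endo isomer (CO2 bridge on the β face); the exo isomer would collapse to the same diene.

**Step 1**
Reactants: 1 4-hydroxy-6-methyl-2H-pyran-2-one; 2 3-methylbut-2-en-1-ol (prenol)
Product: 3 6-methyl-4-[(3-methylbut-2-en-1-yl)oxy]-2H-pyran-2-one
Conditions: PPh3, DIAD, THF, 0→23 °C
Reagents that add atoms: none
Why: Mitsunobu etherification of this acidic vinylogous acid with a primary allylic alcohol is known to alkylate O4, whereas a prenyl halide with base would also alkylate C3.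

**Step 2**
Reactants: 3 6-methyl-4-[(3-methylbut-2-en-1-yl)oxy]-2H-pyran-2-one
Product: 5 4-methoxy-6-methyl-3-(2-methylbut-3-en-2-yl)-2H-pyran-2-one, via hydroxypyrone 4 (not isolated)
Conditions: PhMe, 110 °C; cool, then K2CO3, Me2SO4, acetone, 23→50 °C
Reagents that add atoms: dimethyl sulfate, COS(=O)(=O)OC
Why: The Claisen rearrangement of the allyl vinyl ether unit O4–C4=C3 carries the dimethyl-substituted allyl terminus to C3, and O-methylation with a hard electrophile in the same flask traps the acidic enol before it can add to its own vinyl group.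

**Step 3**
Reactants: 5 4-methoxy-6-methyl-3-(2-methylbut-3-en-2-yl)-2H-pyran-2-one
Product: 7 2-(4-methoxy-6-methyl-2-oxo-2H-pyran-3-yl)-2-methylpropanal, via vicinal diol 6 (not isolated)
Conditions: OsO4 (2 mol %), NaIO4, 2,6-lutidine, 1,4-dioxane–H2O, 23 °C
Reagents that add atoms: osmium tetroxide, O=[Os](=O)(=O)=O; sodium periodate, [Na+].[O-]I(=O)(=O)=O
Why: In this Lemieux–Johnson cleavage OsO4 takes the isolated monosubstituted alkene in preference to the conjugated, more substituted pyrone double bonds, and the aldehyde formed has no α-hydrogen.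

**Step 4**
Reactants: 7 2-(4-methoxy-6-methyl-2-oxo-2H-pyran-3-yl)-2-methylpropanal; 8 (4-bromobut-1-yn-1-yl)trimethylsilane
Product: 10 rac-3-[3-hydroxy-2-methyl-7-(trimethylsilyl)hept-6-yn-2-yl]-4-methoxy-6-methyl-2H-pyran-2-one, via butynylmagnesium bromide 9 (not isolated)
Conditions: 8, Mg, THF, 23→40 °C; then 7, THF, −78 °C, cold quench
Reagents that add atoms: none
Why: In this Grignard addition at −78 °C the aldehyde should outcompete the pyrone carbonyl, a vinylogous carbonate screened by the tert-alkyl group, the cold quench keeps the alkoxide from attacking the pyrone, and the racemic carbinol centre is erased in step 5.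

**Step 5**
Reactants: 10 rac-3-[3-hydroxy-2-methyl-7-(trimethylsilyl)hept-6-yn-2-yl]-4-methoxy-6-methyl-2H-pyran-2-one
Product: 11 4-methoxy-6-methyl-3-[2-methyl-3-oxo-7-(trimethylsilyl)hept-6-yn-2-yl]-2H-pyran-2-one
Conditions: Dess–Martin periodinane, CH2Cl2, 23 °C
Reagents that add atoms: none
Why: Dess–Martin oxidation handles hindered secondary alcohols under near-neutral conditions that leave the pyrone and the silylalkyne untouched.

**Step 6**
Reactants: 11 4-methoxy-6-methyl-3-[2-methyl-3-oxo-7-(trimethylsilyl)hept-6-yn-2-yl]-2H-pyran-2-one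
Product: 12 3-[(3S)-3-hydroxy-2-methyl-7-(trimethylsilyl)hept-6-yn-2-yl]-4-methoxy-6-methyl-2H-pyran-2-one
Conditions: (R)-Me-CBS [(R)-1-methyl-3,3-diphenyltetrahydro-1H,3H-pyrrolo[1,2-c][1,3,2]oxazaborole] (20 mol %), BH3·SMe2, THF, −20 °C
Reagents that add atoms: none
Why: In this Corey–Bakshi–Shibata reduction the quaternary C4 is the large group and the C2 methylene the small one, as in tert-alkyl alkyl ketones, so the (R)-catalyst should give the (S)-carbinol (future 3β-oxygen), while the C-silyl group protects the alkyne from hydroboration.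

**Step 7**
Reactants: 12 3-[(3S)-3-hydroxy-2-methyl-7-(trimethylsilyl)hept-6-yn-2-yl]-4-methoxy-6-methyl-2H-pyran-2-one
Product: 13 4-methoxy-6-methyl-3-[(3S)-2-methyl-3-(triethylsilyloxy)-7-(trimethylsilyl)hept-6-yn-2-yl]-2H-pyran-2-one
Conditions: Et3SiOTf, 2,6-lutidine, CH2Cl2, −78→0 °C
Reagents that add atoms: triethylsilyl trifluoromethanesulfonate, CC[Si](CC)(CC)OS(=O)(=O)C(F)(F)F
Why: Silyl triflate silylation covers the neopentyl-type alcohol without strong base, blocks its cyclisation onto the pyrone, and installs a group that can later be removed under buffered fluoride despite the neighbouring quaternary carbon.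

**Step 8**
Reactants: 13 4-methoxy-6-methyl-3-[(3S)-2-methyl-3-(triethylsilyloxy)-7-(trimethylsilyl)hept-6-yn-2-yl]-2H-pyran-2-one
Product: 14 4-methoxy-6-methyl-3-[(3S)-2-methyl-3-(triethylsilyloxy)hept-6-yn-2-yl]-2H-pyran-2-one
Conditions: AgNO3 (10 mol %), CH2Cl2–MeOH–H2O, 23 °C
Reagents that add atoms: none
Why: Silver-catalysed protiodesilylation cleaves only the alkynyl C–Si bond under neutral conditions, which spares the silyl ether and avoids the methoxide that could open the pyrone.

**Step 9**
Reactants: 14 4-methoxy-6-methyl-3-[(3S)-2-methyl-3-(triethylsilyloxy)hept-6-yn-2-yl]-2H-pyran-2-one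
Product: 15 methyl (6S)-7-(4-methoxy-6-methyl-2-oxo-2H-pyran-3-yl)-7-methyl-6-(triethylsilyloxy)oct-2-ynoate
Conditions: PdCl2 (5 mol %), CuCl2, NaOAc, CO (1 atm), MeOH, 23 °C
Reagents that add atoms: carbon monoxide, [C-]#[O+]; methanol, CO
Why: Palladium-catalysed oxidative methoxycarbonylation of a terminal alkyne (alkynyl complex of divalent palladium, CO insertion, methanolysis, reoxidation of zerovalent palladium by CuCl2) runs in acetate buffer and is preferred to a lithium acetylide, whose base would first deprotonate the acidic 6-methyl group of the pyrone.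

**Step 10**
Reactants: 15 methyl (6S)-7-(4-methoxy-6-methyl-2-oxo-2H-pyran-3-yl)-7-methyl-6-(triethylsilyloxy)oct-2-ynoate
Product: 16 methyl (2Z,6S)-7-(4-methoxy-6-methyl-2-oxo-2H-pyran-3-yl)-3,7-dimethyl-6-(triethylsilyloxy)oct-2-enoate
Conditions: Me2CuLi (from CuI and MeLi), THF, −78 °C; MeOH quench at −78 °C
Reagents that add atoms: methyllithium, [Li]C (delivered as Me2CuLi, [Li+].C[Cu-]C)
Why: Syn-carbocupration of a 2-ynoate places CH3 and copper on the same side, protonation at −78 °C with retention gives the Z-enoate with C1 cis to C11, and the ynoate is far more electrophilic than the donor-substituted, shielded pyrone.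

**Step 11**
Reactants: 16 methyl (2Z,6S)-7-(4-methoxy-6-methyl-2-oxo-2H-pyran-3-yl)-3,7-dimethyl-6-(triethylsilyloxy)oct-2-enoate
Product: 18 methyl (3S,9R,10R)-6-methoxy-3-(triethylsilyloxy)drima-5,7-dien-11-oate (3β-OSiEt3; 10β-CH3; 9β-H), via bridged lactone 17 (not isolated)
Conditions: 1,2-dichlorobenzene (0.01 M), BHT (10 mol %), 180 °C, sealed base-washed tube, Ar
Reagents that add atoms: none
Why: On heating, the 4-methoxy-2-pyrone acts as an electron-rich diene through C3 and C6 and the tethered Z-enoate as dienophile in an asynchronous, normal-electron-demand intramolecular Diels–Alder reaction that joins nucleophilic pyrone C3 (future C5) to the enoate β-carbon C10 and pyrone C6 (future C8) to C9, after which the 2-oxabicyclo[2.2.2]octenone 17 expels CO2 by retro-[4+2] at the same temperature and leaves the 5,7-dien-6-yl methyl ether, a masked 7-en-6-one. The closest known reaction type is the thermal intramolecular cycloaddition of 2-pyrones to tethered alkenes with CO2 extrusion to cyclohexadienes, a class that already includes closures onto fully substituted alkene carbons, so this is known chemistry carried to a more crowded C5–C10 bond. Ring A closes in the fused mode as a six-membered ring through the four-atom tether C4–C3–C2–C1, its folding helped by the gem-dimethyl group on C4, and ring B closes as the six-membered ring of the [4+2] adduct (C5 to C10). C9 is fixed against C10 by suprafacial addition to the Z-alkene, which leaves the ester carbon C11 on the same side of ring B as C1 and thus opposite to the C10 methyl, and C10 is fixed against C3 by a chair-like tether with the C10 methyl axial, C9 equatorial and the silyloxy group equatorial, because an axial silyloxy group would be syn-axial to the pyrone ring atom on C5; the outcome is the 3β,10β relation. Only π-facial selectivity is therefore required, since the tether and the matched polarity dictate the regiochemistry and the endo or exo mode is erased once C5 and C8 are sp2. In 18 H-9 is pseudo-equatorial and poorly aligned with the diene, which should hold back a 1,5-hydrogen shift, while BHT, dilution and base-washed glass guard the Z-alkene and the dienol ether.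

**Step 12**
Reactants: 18 methyl (3S,9R,10R)-6-methoxy-3-(triethylsilyloxy)drima-5,7-dien-11-oate
Product: 19 methyl (3S,9R,10R)-3-hydroxy-6-methoxydrima-5,7-dien-11-oate
Conditions: n-Bu4NF, AcOH (1:1), THF, 0→23 °C
Reagents that add atoms: none
Why: Fluoride desilylation buffered with acetic acid is neither basic enough to epimerise C9 next to the ester nor acidic enough to hydrolyse the dienol ether.

**Step 13**
Reactants: 19 methyl (3S,9R,10R)-3-hydroxy-6-methoxydrima-5,7-dien-11-oate
Product: 20 methyl (9R,10R)-6-methoxy-3-oxodrima-5,7-dien-11-oate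
Conditions: Dess–Martin periodinane, pyridine, CH2Cl2, 0 °C
Reagents that add atoms: none
Why: Dess–Martin oxidation with pyridine to absorb the acetic acid preserves the dienol ether, and the new ketone cannot move into conjugation because C4 is quaternary.

**Step 14**
Reactants: 20 methyl (9R,10R)-6-methoxy-3-oxodrima-5,7-dien-11-oate
Product: 22 (3R,9R,10R)-6-methoxydrima-5,7-diene-3,11-diol (3α-OH; 9β-H), via 3α-hydroxy ester 21 (not isolated)
Conditions: LiBH(s-Bu)3, THF, −78 °C; then LiAlH4, −78→0 °C
Reagents that add atoms: none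
Why: The bulky trialkylborohydride avoids the axial path and attacks along the equatorial one, as known for 4,4-dimethyl-3-oxo terpenoids, to give the axial 3α-alcohol (3R), and LiAlH4 reduction of the ester in the same flask removes the only acidifying group at C9.

**Step 15**
Reactants: 22 (3R,9R,10R)-6-methoxydrima-5,7-diene-3,11-diol; 23 isofraxidin (7-hydroxy-6,8-dimethoxy-2H-chromen-2-one)
Product: 24 7-{[(3R,9R,10R)-3-hydroxy-6-methoxydrima-5,7-dien-11-yl]oxy}-6,8-dimethoxy-2H-chromen-2-one
Conditions: PPh3 and DIAD premixed, THF, 0 °C; then 22 and 23, 0→23 °C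
Reagents that add atoms: none
Why: The Mitsunobu etherification activates the primary C11 hydroxyl far faster than the axial C3 hydroxyl beside the quaternary carbon, the acidic phenol is a competent nucleophile, and preforming the betaine leaves no free azodicarboxylate to add to the diene.

**Step 16**
Reactants: 24 7-{[(3R,9R,10R)-3-hydroxy-6-methoxydrima-5,7-dien-11-yl]oxy}-6,8-dimethoxy-2H-chromen-2-one; 25 3-methylbutanoyl chloride
Product: 26 (3R,9R,10R)-11-[(6,8-dimethoxy-2-oxo-2H-chromen-7-yl)oxy]-6-methoxydrima-5,7-dien-3-yl 3-methylbutanoate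
Conditions: Et3N, DMAP, CH2Cl2, 23 °C
Reagents that add atoms: none
Why: DMAP-catalysed acylation esterifies hindered axial terpenoid alcohols with retention at C3, and the basic medium is harmless while the enone is still masked.

**Step 17**
Reactants: 26 (3R,9R,10R)-11-[(6,8-dimethoxy-2-oxo-2H-chromen-7-yl)oxy]-6-methoxydrima-5,7-dien-3-yl 3-methylbutanoate
Product: 27 (3R,5R,9R,10R)-11-[(6,8-dimethoxy-2-oxo-2H-chromen-7-yl)oxy]-6-oxodrim-7-en-3-yl 3-methylbutanoate (target)
Conditions: aq. HCl (0.5 M, cat.), THF, 0 °C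
Reagents that add atoms: water, O
Why: In this acid-catalysed enol ether hydrolysis the proton adds at C5 on the α face, away from the axial 4β and 10β methyl groups, C5 then lies next to the ketone and can settle into the more stable trans fusion (5α-H), and unmasking last in acid avoids base-induced vinylogous loss of the aryloxide through C9.

**Compound list**
1 | 4-hydroxy-6-methyl-2H-pyran-2-one | CC1=CC(O)=CC(=O)O1 | starting material
2 | 3-methylbut-2-en-1-ol | CC(C)=CCO | starting material
3 | 6-methyl-4-[(3-methylbut-2-en-1-yl)oxy]-2H-pyran-2-one | CC(C)=CCOC1=CC(=O)OC(C)=C1 | intermediate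
4 | 4-hydroxy-6-methyl-3-(2-methylbut-3-en-2-yl)-2H-pyran-2-one | OC1=C(C(C)(C)C=C)C(=O)OC(C)=C1 | intermediate
5 | 4-methoxy-6-methyl-3-(2-methylbut-3-en-2-yl)-2H-pyran-2-one | COC1=C(C(C)(C)C=C)C(=O)OC(C)=C1 | intermediate
6 | 3-(3,4-dihydroxy-2-methylbutan-2-yl)-4-methoxy-6-methyl-2H-pyran-2-one (racemic) | COC1=C(C(C)(C)C(O)CO)C(=O)OC(C)=C1 | intermediate
7 | 2-(4-methoxy-6-methyl-2-oxo-2H-pyran-3-yl)-2-methylpropanal | COC1=C(C(C)(C)C=O)C(=O)OC(C)=C1 | intermediate
8 | (4-bromobut-1-yn-1-yl)trimethylsilane | C[Si](C)(C)C#CCCBr | starting material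
9 | [4-(trimethylsilyl)but-3-yn-1-yl]magnesium bromide | C[Si](C)(C)C#CCC[Mg]Br | intermediate
10 | rac-3-[3-hydroxy-2-methyl-7-(trimethylsilyl)hept-6-yn-2-yl]-4-methoxy-6-methyl-2H-pyran-2-one | COC1=C(C(C)(C)C(O)CCC#C[Si](C)(C)C)C(=O)OC(C)=C1 | intermediate
11 | 4-methoxy-6-methyl-3-[2-methyl-3-oxo-7-(trimethylsilyl)hept-6-yn-2-yl]-2H-pyran-2-one | COC1=C(C(C)(C)C(=O)CCC#C[Si](C)(C)C)C(=O)OC(C)=C1 | intermediate
12 | 3-[(3S)-3-hydroxy-2-methyl-7-(trimethylsilyl)hept-6-yn-2-yl]-4-methoxy-6-methyl-2H-pyran-2-one | COC1=C(C(C)(C)[C@@H](O)CCC#C[Si](C)(C)C)C(=O)OC(C)=C1 | intermediate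
13 | 4-methoxy-6-methyl-3-[(3S)-2-methyl-3-(triethylsilyloxy)-7-(trimethylsilyl)hept-6-yn-2-yl]-2H-pyran-2-one | COC1=C(C(C)(C)[C@@H](O[Si](CC)(CC)CC)CCC#C[Si](C)(C)C)C(=O)OC(C)=C1 | intermediate
14 | 4-methoxy-6-methyl-3-[(3S)-2-methyl-3-(triethylsilyloxy)hept-6-yn-2-yl]-2H-pyran-2-one | COC1=C(C(C)(C)[C@@H](O[Si](CC)(CC)CC)CCC#C)C(=O)OC(C)=C1 | intermediate
15 | methyl (6S)-7-(4-methoxy-6-methyl-2-oxo-2H-pyran-3-yl)-7-methyl-6-(triethylsilyloxy)oct-2-ynoate | COC1=C(C(C)(C)[C@@H](O[Si](CC)(CC)CC)CCC#CC(=O)OC)C(=O)OC(C)=C1 | intermediate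
16 | methyl (2Z,6S)-7-(4-methoxy-6-methyl-2-oxo-2H-pyran-3-yl)-3,7-dimethyl-6-(triethylsilyloxy)oct-2-enoate | COC1=C(C(C)(C)[C@@H](O[Si](CC)(CC)CC)CC/C(C)=C\C(=O)OC)C(=O)OC(C)=C1 | intermediate
17 | methyl 5β,8β-(carbonyloxy)-6-methoxy-3β-(triethylsilyloxy)-9βH-drim-6-en-11-oate (2-oxabicyclo[2.2.2]oct-5-en-3-one core, endo isomer drawn) | COC(=O)[C@@H]1[C@]2(C)C=C(OC)[C@]3(C(=O)O2)C(C)(C)[C@@H](O[Si](CC)(CC)CC)CC[C@]13C | intermediate
18 | methyl (3S,9R,10R)-6-methoxy-3-(triethylsilyloxy)drima-5,7-dien-11-oate | COC(=O)[C@@H]1C(C)=CC(OC)=C2C(C)(C)[C@@H](O[Si](CC)(CC)CC)CC[C@]12C | intermediate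
19 | methyl (3S,9R,10R)-3-hydroxy-6-methoxydrima-5,7-dien-11-oate | COC(=O)[C@@H]1C(C)=CC(OC)=C2C(C)(C)[C@@H](O)CC[C@]12C | intermediate
20 | methyl (9R,10R)-6-methoxy-3-oxodrima-5,7-dien-11-oate | COC(=O)[C@@H]1C(C)=CC(OC)=C2C(C)(C)C(=O)CC[C@]12C | intermediate
21 | methyl (3R,9R,10R)-3-hydroxy-6-methoxydrima-5,7-dien-11-oate | COC(=O)[C@@H]1C(C)=CC(OC)=C2C(C)(C)[C@H](O)CC[C@]12C | intermediate
22 | (3R,9R,10R)-6-methoxydrima-5,7-diene-3,11-diol | OC[C@@H]1C(C)=CC(OC)=C2C(C)(C)[C@H](O)CC[C@]12C | intermediate
23 | isofraxidin (7-hydroxy-6,8-dimethoxy-2H-chromen-2-one) | COc1cc2ccc(=O)oc2c(OC)c1O | starting material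
24 | 7-{[(3R,9R,10R)-3-hydroxy-6-methoxydrima-5,7-dien-11-yl]oxy}-6,8-dimethoxy-2H-chromen-2-one | COc1cc2ccc(=O)oc2c(OC)c1OC[C@@H]1C(C)=CC(OC)=C2C(C)(C)[C@H](O)CC[C@]12C | intermediate
25 | 3-methylbutanoyl chloride | CC(C)CC(=O)Cl | starting material
26 | (3R,9R,10R)-11-[(6,8-dimethoxy-2-oxo-2H-chromen-7-yl)oxy]-6-methoxydrima-5,7-dien-3-yl 3-methylbutanoate | COc1cc2ccc(=O)oc2c(OC)c1OC[C@@H]1C(C)=CC(OC)=C2C(C)(C)[C@H](OC(=O)CC(C)C)CC[C@]12C | intermediate
27 | (3R,5R,9R,10R)-11-[(6,8-dimethoxy-2-oxo-2H-chromen-7-yl)oxy]-6-oxodrim-7-en-3-yl 3-methylbutanoate (3α-acyloxy, 5α-H, 9β-H, 10β-CH3) | COc1cc2ccc(=O)oc2c(OC)c1OC[C@@H]1C(C)=CC(=O)[C@H]2C(C)(C)[C@H](OC(=O)CC(C)C)CC[C@]12C | target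

**Total steps:** 17. **Longest linear sequence:** 17 (from 1).

**Steps most likely to fail**

**Step 11.** The cycloaddition may be too slow at temperatures the substrate tolerates, because the leading C5–C10 bond joins two fully substituted carbons next to quaternary C4. Long heating invites Z-to-E isomerisation of the enoate through a 1,5-hydrogen shift, migration of H-9 around the new diene, and erosion of facial selectivity through boat-like tether conformations.

The fallback sets out from 16 and returns at 22. It raises the dienophile to the aldehyde level, so that the [4+2] event runs under Lewis acid activation well below the temperature of CO2 loss and the two events are separated.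
- i-Bu2AlH (CH2Cl2, −78 °C) reduces the enoate to the Z-allylic alcohol F1; the pyrone carbonyl is a shielded vinylogous carbonate.
- MnO2 (CH2Cl2, 23 °C) gives the Z-enal F2.
- Me2AlCl (CH2Cl2, −78→−20 °C) should close both rings to the bridged lactone aldehyde F3.
- Short warming in toluene (about 100 °C) releases CO2 to give the dienyl aldehyde F4.
- Buffered n-Bu4NF gives the 3β-hydroxy aldehyde F5.
- Dess–Martin periodinane with pyridine gives the 3-oxo aldehyde F6.
- Excess LiBH(s-Bu)3 at −78 °C reduces both carbonyl groups to 22.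

**Step 15.** Substitution at the β-branched C11 by a phenol flanked by two methoxy groups may be slow. That would allow elimination of the activated alcohol toward allylic C9, or addition of azodicarboxylate to the diene.

The fallback sets out from 22 and returns at 24. It replaces the redox condensation by a two-stage Williamson synthesis without any azo reagent. Selective sulfonylation of the primary hydroxyl (MsCl, Et3N, CH2Cl2, −30 °C) gives the primary mesylate F7. The caesium phenoxide of 23 (Cs2CO3, DMF, 50 °C) then displaces it.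

**Step 14.** Facial selectivity of hydride delivery may be poor, because C5 is sp2. The missing 5α-hydrogen opens the axial trajectory, and allylic strain between the 6-methoxy group and C4 may distort the ring A chair.

The fallback sets out from 20 and returns at 21. It replaces substrate control by catalyst control. The reagents are (S)-Me-CBS [(S)-1-methyl-3,3-diphenyltetrahydro-1H,3H-pyrrolo[1,2-c][1,3,2]oxazaborole] and catecholborane in toluene at −40 °C. The catalyst reads quaternary C4 as the large and the C2 methylene as the small substituent, delivers hydride to the β face and gives the (3R)-alcohol. This fallback makes no new compound F0, and the LiAlH4 stage then follows as in step 14.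

**Further compounds**
F1 | step 11 | 3-[(3S,6Z)-8-hydroxy-2,6-dimethyl-3-(triethylsilyloxy)oct-6-en-2-yl]-4-methoxy-6-methyl-2H-pyran-2-one | COC1=C(C(C)(C)[C@@H](O[Si](CC)(CC)CC)CC/C(C)=C\CO)C(=O)OC(C)=C1
F2 | step 11 | (2Z,6S)-7-(4-methoxy-6-methyl-2-oxo-2H-pyran-3-yl)-3,7-dimethyl-6-(triethylsilyloxy)oct-2-enal | COC1=C(C(C)(C)[C@@H](O[Si](CC)(CC)CC)CC/C(C)=C\C=O)C(=O)OC(C)=C1
F3 | step 11 | 5β,8β-(carbonyloxy)-6-methoxy-3β-(triethylsilyloxy)-9βH-drim-6-en-11-al (endo isomer drawn) | O=C[C@@H]1[C@]2(C)C=C(OC)[C@]3(C(=O)O2)C(C)(C)[C@@H](O[Si](CC)(CC)CC)CC[C@]13C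
F4 | step 11 | (3S,9R,10R)-6-methoxy-3-(triethylsilyloxy)drima-5,7-dien-11-al | O=C[C@@H]1C(C)=CC(OC)=C2C(C)(C)[C@@H](O[Si](CC)(CC)CC)CC[C@]12C
F5 | step 11 | (3S,9R,10R)-3-hydroxy-6-methoxydrima-5,7-dien-11-al | O=C[C@@H]1C(C)=CC(OC)=C2C(C)(C)[C@@H](O)CC[C@]12C
F6 | step 11 | (9R,10R)-6-methoxy-3-oxodrima-5,7-dien-11-al | O=C[C@@H]1C(C)=CC(OC)=C2C(C)(C)C(=O)CC[C@]12C
F7 | step 15 | (3R,9R,10R)-3-hydroxy-6-methoxydrima-5,7-dien-11-yl methanesulfonate | CS(=O)(=O)OC[C@@H]1C(C)=CC(OC)=C2C(C)(C)[C@H](O)CC[C@]12C
F0 | step 14 | none | none
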